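Its constants were set for the occasion; what happens was integrated by code.

In this closed flask the fractions of the charge in the five species, with side product and homo dimer counted double, add up to one at every moment, so once I had dropped the over-reaction product from the reckoning, target, side product and homo dimer gave me the substrate as well.

| setting | gamma | zeta | beta |
|---|---|---|---|
| substrate | 1.0 M | 1.0 M | 1.0 M |
| time | 6.0 h | 12 h | 25 h |

- which of these there is most of at the end, counted by the substrate in it, gamma (substrate / side product / target)
- which of these there is most of at the end, counted by the substrate in it, zeta (substrate / side product / target)
- which of these there is most of at the end, counted by the substrate in it, beta (substrate / side product / target)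
- the largest of these amounts at the end, in percent of the substrate charged, gamma
- the largest of these amounts at the end, in percent of the substrate charged, zeta
- the largest of these amounts at the end, in percent of the substrate charged, beta

I held beta against its neighbour with 0.25 M of substrate, read at the same 25 h, which looks like the same recipe made thinner. Target grows with the net constant g = 0.355 L mol⁻¹ h⁻¹, the target-making step less the side-product step, from a seed laid by the uncatalysed step. Early on the substrate falls mainly to homo dimer, whose starting rate is faster than the uncatalysed one. I wrote d = 0.0228 L mol⁻¹ h⁻¹, and dropped the over-reaction, whose constant is far smaller than 0.0400 L mol⁻¹ h⁻¹ times the charge.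

With substrate at one over (one plus d·c·t), the target rate integrates in closed form: target = seed·(e^n − one), where seed = 0.00163 h⁻¹/(g·c) and n = (g/d)·ln(one plus d·c·t). Beta reached 7.02 and the neighbour 2.07 of what I called the growth count, the number of e-foldings target has made. The mark is ln(one/seed), where the formula fills the charge. Beta's seed of 0.459% sets it at 5.38, and beta passed it. The neighbour's seed is larger, 1.84%, but its mark of 4.00 stayed ahead of its count.

Each target gained brings r = 0.225 of side product, the selectivity factor. Gamma's count of 2.00 gave target 2.92% and substrate 84.4%. Zeta's 3.77 gave target 19.4% and substrate 54.8%. For beta I froze homo dimer at its halfway value, 22.2%, took the substrate as gone, and got target 63.5%.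

The forecast named substrate, substrate and target, at 86%, 62% and 59%, reading “autocatalysis with a long induction period”. The simulation gave substrate at 84.9% in gamma, substrate at 61.7% in zeta and target at 59.0% in beta, against my 84.4%, 54.8% and 63.5%.

    substrate + target → 2 target (k1 = 0.395 L mol⁻¹ h⁻¹)
    substrate → target (k2 = 0.00163 h⁻¹)
    substrate + target → side product (k3 = 0.0400 L mol⁻¹ h⁻¹)
    target → over-reaction product (k4 = 9.75 × 10⁻⁵ h⁻¹)
    2 substrate → homo dimer (k5 = 0.0114 L mol⁻¹ h⁻¹)

The neighbour took the same reckoning. Its count of 2.07 on a seed of 1.84% gave target 12.8%, and the balance left substrate 71.9%, whereas beta's count of 7.02 had passed its mark. The neighbour itself read target 11.4% and side product 1.75%, and the species holding most at 25.0 h was substrate, at 75.5%.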